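**Strategy.** Everything rests on cutting the bond between the benzylic CH2 on C6 of the chroman and the quaternary C2 of the furanone. C2 is flanked by the ester carbonyl and ring O1 and is vinylogous through C3=C4 to the lactone C5=O, so its C–H is acidic and gives a planar, aromatic 2-furanolate. The key step is a catalytic enantioselective phase-transfer benzylation of the racemic 4-O-TIPS butenolide with 6-(bromomethyl)-2,2-dimethylchroman, whose ring oxygen para to the CH2 activates the bromide: one operation joins both halves and sets the only stereocentre, (R). Desilylation of the enol ether then gives the target.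

Key step: step 5

Remark on the chemistry: the absolute sense of induction of the phase-transfer catalyst on this furanolate cannot be predicted with certainty. The catalyst enantiomer used is the one that favours the (R)-product. Furanone numbering throughout: O1, C2 (quaternary), C3 (phenyl), C4 (enol oxygen), C5 (lactone C=O).

**Step 1**
Reactants: 1 methyl phenylpyruvate; 2 methyl glyoxylate (freshly distilled)
Product: 5 rac-methyl 5-oxo-3-phenyl-4-[(triisopropylsilyl)oxy]-2,5-dihydrofuran-2-carboxylate, via aldol adduct 3 (not isolated), via hydroxybutenolide 4 (not isolated)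
Conditions: DBU (1.05 equiv), MeCN, 0 °C → rt; then TIPSCl (1.2 equiv), rt
Reagents that add atoms: triisopropylsilyl chloride, CC(C)[Si](Cl)(C(C)C)C(C)C
Why: Cross-aldol of the enolised arylpyruvate at its benzylic carbon onto the far more electrophilic glyoxylate aldehyde, 5-exo-trig lactonisation of the alkoxide onto the pyruvate ester (isotetronic acid synthesis) and O-silylation of the resulting DBU enolate at its hard oxygen should give 5, whose racemic C2–H centre is erased in step 5.

**Step 2**
Reactants: 6 4-bromophenol; 7 isoprene
Product: 9 6-bromo-2,2-dimethylchroman, via ortho-prenylphenol 8 (not isolated)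
Conditions: AgOTf (5 mol %), ClCH2CH2Cl, rt
Reagents that add atoms: none
Why: Acid-catalysed Friedel–Crafts ortho-prenylation of the phenol by isoprene followed by Markovnikov 6-endo hydroalkoxylation of the trisubstituted alkene (phenol–diene chroman annulation) should give 9, the para-bromine blocking para attack and marking the later C6.

**Step 3**
Reactants: 9 6-bromo-2,2-dimethylchroman
Product: 11 (2,2-dimethylchroman-6-yl)methanol, via aryllithium 10 (not isolated)
Conditions: n-BuLi, THF, −78 °C; then (CH2O)n, −78 °C → rt; H2O
Reagents that add atoms: paraformaldehyde (as formaldehyde), C=O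
Why: Bromine–lithium exchange followed by addition of the aryllithium to monomeric formaldehyde should give the benzylic alcohol, the chroman ether being inert to n-BuLi at −78 °C.

**Step 4**
Reactants: 11 (2,2-dimethylchroman-6-yl)methanol
Product: 12 6-(bromomethyl)-2,2-dimethylchroman
Conditions: PBr3 (0.4 equiv), Et2O, 0 °C; used at once without chromatography
Reagents that add atoms: phosphorus tribromide, BrP(Br)Br
Why: SN2 bromination of a primary para-alkoxybenzylic alcohol with PBr3 is the standard way to such labile electron-rich benzyl bromides.

**Step 5**
Reactants: 5 rac-methyl 5-oxo-3-phenyl-4-[(triisopropylsilyl)oxy]-2,5-dihydrofuran-2-carboxylate; 12 6-(bromomethyl)-2,2-dimethylchroman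
Product: 14 methyl (2R)-2-[(2,2-dimethylchroman-6-yl)methyl]-5-oxo-3-phenyl-4-[(triisopropylsilyl)oxy]-2,5-dihydrofuran-2-carboxylate, via furanolate 13 (not isolated)
Conditions: the enantiomer of 3,4,5-trifluorophenyl-NAS bromide (binaphthyl spiro ammonium salt, 5 mol %) that gives (R)-14, Cs2CO3 (solid, 2 equiv), toluene, −40 °C, Ar
Reagents that add atoms: none
Why: Solid Cs2CO3 removes the C2–H of 5 (flanked by the ester C=O and ring O1, vinylogous through C3=C4 to the lactone C5=O) to give the planar 6π 2-furanolate 13, which enters toluene as a tight ion pair with the C2-symmetric binaphthyl ammonium cation and is C-benzylated by 12 in an SN2 step that the para ring oxygen of the chroman accelerates. The closest known reaction type is the asymmetric phase-transfer benzylation of cyclic β-keto esters and of α-substituted malonates to quaternary α-carbons. No ring is closed. The new quaternary stereocentre C2 is set by the catalyst alone: its aryl walls cover one enantiotopic face of the ion-paired furanolate and 12 approaches the open face, the catalyst enantiomer being chosen to deliver the (R) product. The step needs C2- rather than C4- or O-alkylation: the bulky OTIPS group shields C4 and the neighbouring furanolate oxygen, the ester makes C2 the malonate-like terminus, and only attack at C2 keeps the C3=C4–C5=O enone conjugated to the phenyl ring. The product has no acidic C–H, so it can be neither alkylated again nor racemised under the conditions.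

**Step 6**
Reactants: 14 methyl (2R)-2-[(2,2-dimethylchroman-6-yl)methyl]-5-oxo-3-phenyl-4-[(triisopropylsilyl)oxy]-2,5-dihydrofuran-2-carboxylate
Product: 15 4'-dehydroxy aspernolide A [methyl (2R)-2-[(2,2-dimethylchroman-6-yl)methyl]-4-hydroxy-5-oxo-3-phenyl-2,5-dihydrofuran-2-carboxylate]
Conditions: Et3N·3HF, THF, rt; dilute aqueous acid work-up
Reagents that add atoms: none
Why: Fluoride-mediated Si–O cleavage of the silyl enol ether under weakly acidic, non-basic conditions should free the C4 enol without touching the methyl ester, lactone or chroman ether, and without the base-induced ring opening or retro-aldol that could endanger the quaternary C2.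

**Compound list**
1 | methyl phenylpyruvate (methyl 2-oxo-3-phenylpropanoate) | COC(=O)C(=O)Cc1ccccc1 | starting material
2 | methyl glyoxylate | COC(=O)C=O | starting material
3 | dimethyl 2-hydroxy-4-oxo-3-phenylpentanedioate (aldol adduct, racemic diastereomer mixture, as alkoxide in the flask) | COC(=O)C(O)C(c1ccccc1)C(=O)C(=O)OC | intermediate
4 | rac-methyl 4-hydroxy-5-oxo-3-phenyl-2,5-dihydrofuran-2-carboxylate (as DBU enolate in the flask) | COC(=O)C1OC(=O)C(O)=C1c1ccccc1 | intermediate
5 | rac-methyl 5-oxo-3-phenyl-4-[(triisopropylsilyl)oxy]-2,5-dihydrofuran-2-carboxylate | COC(=O)C1OC(=O)C(O[Si](C(C)C)(C(C)C)C(C)C)=C1c1ccccc1 | intermediate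
6 | 4-bromophenol | Oc1ccc(Br)cc1 | starting material
7 | isoprene | C=CC(C)=C | starting material
8 | 4-bromo-2-(3-methylbut-2-en-1-yl)phenol | CC(C)=CCc1cc(Br)ccc1O | intermediate
9 | 6-bromo-2,2-dimethylchroman | CC1(C)CCc2cc(Br)ccc2O1 | intermediate
10 | (2,2-dimethylchroman-6-yl)lithium | [Li]c1ccc2OC(C)(C)CCc2c1 | intermediate
11 | (2,2-dimethylchroman-6-yl)methanol | OCc1ccc2OC(C)(C)CCc2c1 | intermediate
12 | 6-(bromomethyl)-2,2-dimethylchroman | BrCc1ccc2OC(C)(C)CCc2c1 | intermediate
13 | caesium 5-(methoxycarbonyl)-4-phenyl-3-[(triisopropylsilyl)oxy]furan-2-olate (ion-paired with the catalyst cation in toluene) | COC(=O)C1=C(c2ccccc2)C(O[Si](C(C)C)(C(C)C)C(C)C)=C([O-])O1.[Cs+] | intermediate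
14 | methyl (2R)-2-[(2,2-dimethylchroman-6-yl)methyl]-5-oxo-3-phenyl-4-[(triisopropylsilyl)oxy]-2,5-dihydrofuran-2-carboxylate | COC(=O)[C@]1(Cc2ccc3c(c2)CCC(C)(C)O3)OC(=O)C(O[Si](C(C)C)(C(C)C)C(C)C)=C1c1ccccc1 | intermediate
15 | 4'-dehydroxy aspernolide A, (R) | COC(=O)[C@]1(Cc2ccc3c(c2)CCC(C)(C)O3)OC(=O)C(O)=C1c1ccccc1 | target

**Step count.** Total: 6 steps. Longest linear sequence: 5 steps (steps 2, 3, 4, 5, 6 from 4-bromophenol).

**Three steps most likely to fail**

Step 5. The chiral cation may fail to discriminate the two faces of the flat furanolate, giving low enantiomeric excess, or alkylation may leak to C4 or to oxygen. The fallback sets out from 4, isolated from the step 1 mixture by acidification before silylation, and from 12. Double deprotonation with LiHMDS (2.2 equiv, THF, −78 °C) should give the dilithium dianion of 4 F1. Its last-formed C2 carbanion should be benzylated by 12 with the classical dianion regiochemistry and without a protecting group, giving racemic 15 F2 after acidic work-up. Resolution by preparative chromatography on a chiral stationary phase (or as a diastereomeric salt of the acidic enol with a chiral amine) removes the (S)-enantiomer F3, and the route is rejoined at 15.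

Step 1. Self-aldol dimerisation of 1 may outrun the cross-aldol, and silyl chloride may be lost to the methanol released in the same flask. The fallback sets out from 1, which is converted with TMSCl/Et3N into the silyl enol ether methyl (Z)-3-phenyl-2-[(trimethylsilyl)oxy]prop-2-enoate F4, a donor that cannot self-condense. A Mukaiyama aldol with 2 (TiCl4, CH2Cl2, −78 °C) should give 3 after aqueous acid, and acid-driven lactonisation (cat. TsOH, toluene) should give isolated 4. Separate silylation (TIPSCl, imidazole, DMF) rejoins the route at 5.

Step 2. Over-prenylation, O-prenylation and incomplete ring closure may give mixtures that are hard to separate. The fallback sets out from 6, which is condensed with 3-methylbut-2-enoic acid in MsOH/P2O5 (Friedel–Crafts acylation and oxa-Michael ring closure ortho to the phenol) to 6-bromo-2,2-dimethylchroman-4-one F5. Deoxygenation of the aryl ketone by ionic hydrogenation (Et3SiH, TFA; Clemmensen reduction as the classical alternative) rejoins the route at 9.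

**Further compounds**
F1 | step 5 | dilithium 5-(methoxycarbonyl)-4-phenylfuran-2,3-diolate (dianion of 4) | COC(=O)C1=C(c2ccccc2)C([O-])=C([O-])O1.[Li+].[Li+]
F2 | step 5 | racemic 15 | COC(=O)C1(Cc2ccc3c(c2)CCC(C)(C)O3)OC(=O)C(O)=C1c1ccccc1
F3 | step 5 | (S)-enantiomer of 15 | COC(=O)[C@@]1(Cc2ccc3c(c2)CCC(C)(C)O3)OC(=O)C(O)=C1c1ccccc1
F4 | step 1 | methyl (Z)-3-phenyl-2-[(trimethylsilyl)oxy]prop-2-enoate | COC(=O)/C(O[Si](C)(C)C)=C/c1ccccc1
F5 | step 2 | 6-bromo-2,2-dimethylchroman-4-one | CC1(C)CC(=O)c2cc(Br)ccc2O1
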